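**Plan**
- Retrosynthesis: the C4 ketone is taken back to a carbinol, the aryl ether bond O1–C8a is cut to give an open-chain bromo-1,3-diol, both carbinols go back to a 1,3-diketone, and this is cut at C2–C3 (Claisen) and at C4–C4a (Friedel–Crafts).
- Enabling feature: O1 is an aryl ether oxygen on C8a of ring A, ortho to C4a. A hydroxyl on C2 reaches C8a through the six-membered pyran ring C, whereas the hydroxyl on C4 could only close a four-membered ring.
- Forward: ring A is acetylated next to bromine (C4–C4a), the chain is joined to the ring B ester (C2–C3), the two carbonyls are reduced in turn, ring C is closed by Pd-catalysed C–O coupling, and C4 is re-oxidised.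
- Stereochemistry: C2 (S) comes from catalyst-controlled transfer hydrogenation with the (S,S)-TsDPEN–Ru catalyst and is carried through the ring closure with retention. The C4 carbinol is set anti by hydroxyl-directed reduction only to have single diastereomers, and is erased in the last step.

Key step: step 5

Remark: flavanone numbering is used throughout; in the open-chain compounds C1 is the future C4 and C3 the future C2. Diketone 5 is drawn as the diketo tautomer although it should exist mainly as the chelated enol.

**Step 1**
Reactants: 1 1-bromo-3,5-dimethoxybenzene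
Product: 2 1-(2-bromo-4,6-dimethoxyphenyl)ethan-1-one
Conditions: AcCl, AlCl3, CH2Cl2, 0 °C
Reagents that add atoms: acetyl chloride CC(=O)Cl
Why: Friedel–Crafts acylation should take place at one of the two equivalent ring carbons that are para to one methoxy group and ortho to the other (next to bromine), the position also taken in Vilsmeier formylation of this arene, in preference to the site squeezed between both methoxy groups, which puts bromine and a methoxy group on either side of the new C4–C4a bond.

**Step 2**
Reactants: 2 1-(2-bromo-4,6-dimethoxyphenyl)ethan-1-one; 3 methyl 3,4,5-trimethoxybenzoate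
Product: 5 1-(2-bromo-4,6-dimethoxyphenyl)-3-(3,4,5-trimethoxyphenyl)propane-1,3-dione, via sodium 1,3-diketonate 4 (not isolated)
Conditions: NaH (2.5 equiv), THF, reflux; then aq. HCl
Reagents that add atoms: none
Why: Crossed Claisen condensation, in which only ketone 2 can enolise, the benzoate cannot self-condense, and irreversible deprotonation of the product to the chelated sodium diketonate should drive formation of the C2–C3 bond to completion.

**Step 3**
Reactants: 5 1-(2-bromo-4,6-dimethoxyphenyl)-3-(3,4,5-trimethoxyphenyl)propane-1,3-dione
Product: 6 (S)-1-(2-bromo-4,6-dimethoxyphenyl)-3-hydroxy-3-(3,4,5-trimethoxyphenyl)propan-1-one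
Conditions: RuCl(p-cymene)[(S,S)-TsDPEN] (1 mol%), HCO2H/Et3N (5:2), CH2Cl2, 30 °C
Reagents that add atoms: none
Why: Noyori–Ikariya asymmetric transfer hydrogenation, in which the Ru–H/N–H unit passes hydride and proton to the carbonyl through an outer-sphere six-membered transition state with the aryl ring held against the η6-arene, so the (S,S)-catalyst should give the (S)-aryl carbinol (the future C2) as it does with acetophenone, while the carbonyl flanked by bromine and methoxy is twisted and shielded and should stay untouched.

**Step 4**
Reactants: 6 (S)-1-(2-bromo-4,6-dimethoxyphenyl)-3-hydroxy-3-(3,4,5-trimethoxyphenyl)propan-1-one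
Product: 7 (1S,3S)-1-(2-bromo-4,6-dimethoxyphenyl)-3-(3,4,5-trimethoxyphenyl)propane-1,3-diol
Conditions: Me4NBH(OAc)3, MeCN/AcOH, −20 °C
Reagents that add atoms: none
Why: Evans–Saksena hydroxyl-directed reduction, in which the C3 hydroxyl exchanges onto boron and hydride is delivered intramolecularly through a chair-like six-membered transition state, should set the new C1 carbinol anti to C3 (1S) and help the hindered carbonyl react; this centre is oxidised away later, so any syn epimer would converge on the same target.

**Step 5**
Reactants: 7 (1S,3S)-1-(2-bromo-4,6-dimethoxyphenyl)-3-(3,4,5-trimethoxyphenyl)propane-1,3-diol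
Product: 8 (2S,4S)-5,7-dimethoxy-2-(3,4,5-trimethoxyphenyl)chroman-4-ol (2,4-cis)
Conditions: Pd(OAc)2 (3 mol%), 2-(di-tert-butylphosphino)-1,1'-binaphthyl (4 mol%), Cs2CO3, toluene, 70 °C
Reagents that add atoms: none
Why: Pd(0) carrying the bulky monophosphine should insert into the C8a–Br bond, carbonate-assisted exchange then places the C3 alkoxide (the future O1) on palladium, and C–O reductive elimination from the seven-membered oxapalladacycle forms the O1–C8a bond and returns Pd(0). The closest known reaction type is the Buchwald–Hartwig intramolecular etherification of aryl bromides with secondary alcohols, which gives chromans from optically active carbinols without loss of configuration. The dihydropyran ring, the only ring formed, closes by exo attack of oxygen on the metal-bound aryl carbon (6-exo with respect to the arene). No stereocentre is created: the C2–O bond is never broken, so C2 stays S, and C4 is a spectator. The step needs selectivity between the two hydroxyls and against β-hydride elimination: the C1 hydroxyl could only close a four-membered benzoxete and, when bound, sits in a five-membered chelate whose C–H bond cannot align with the Pd–O bond, while the tert-butyl groups of the ligand should push reductive elimination of the C3 alkoxide ahead of β-hydride loss. With no carbonyl in the substrate, the carbonate base has no retro-oxa-Michael path by which to racemise C2.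

**Step 6**
Reactants: 8 (2S,4S)-5,7-dimethoxy-2-(3,4,5-trimethoxyphenyl)chroman-4-ol
Product: 9 (S)-5,7-dimethoxy-2-(3,4,5-trimethoxyphenyl)chroman-4-one
Conditions: Dess–Martin periodinane, pyridine, CH2Cl2, 0 °C to rt
Reagents that add atoms: none
Why: Dess–Martin oxidation, by ligand exchange of the only hydroxyl onto iodine(V) and loss of the carbinol hydrogen, should give the C4 ketone under buffered, near-neutral conditions that leave the ether C2–H alone and offer no base strong enough to open the pyranone by a retro-oxa-Michael reaction.

**Compound list**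
1 | 1-bromo-3,5-dimethoxybenzene | COc1cc(Br)cc(OC)c1 | starting material
2 | 1-(2-bromo-4,6-dimethoxyphenyl)ethan-1-one | CC(=O)c1c(Br)cc(OC)cc1OC | intermediate
3 | methyl 3,4,5-trimethoxybenzoate | COC(=O)c1cc(OC)c(OC)c(OC)c1 | starting material
4 | sodium (Z)-3-(2-bromo-4,6-dimethoxyphenyl)-3-oxo-1-(3,4,5-trimethoxyphenyl)prop-1-en-1-olate (sodium 1,3-diketonate of 5, formed in the flask) | [Na+].[O-]/C(=C\C(=O)c1c(Br)cc(OC)cc1OC)c1cc(OC)c(OC)c(OC)c1 | intermediate
5 | 1-(2-bromo-4,6-dimethoxyphenyl)-3-(3,4,5-trimethoxyphenyl)propane-1,3-dione | O=C(CC(=O)c1c(Br)cc(OC)cc1OC)c1cc(OC)c(OC)c(OC)c1 | intermediate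
6 | (S)-1-(2-bromo-4,6-dimethoxyphenyl)-3-hydroxy-3-(3,4,5-trimethoxyphenyl)propan-1-one | O[C@H](c1cc(OC)c(OC)c(OC)c1)CC(=O)c1c(Br)cc(OC)cc1OC | intermediate
7 | (1S,3S)-1-(2-bromo-4,6-dimethoxyphenyl)-3-(3,4,5-trimethoxyphenyl)propane-1,3-diol | O[C@H](c1cc(OC)c(OC)c(OC)c1)C[C@H](O)c1c(Br)cc(OC)cc1OC | intermediate
8 | (2S,4S)-5,7-dimethoxy-2-(3,4,5-trimethoxyphenyl)chroman-4-ol | COc1cc(OC)c2c(c1)O[C@H](c1cc(OC)c(OC)c(OC)c1)C[C@@H]2O | intermediate
9 | (S)-5,7-dimethoxy-2-(3,4,5-trimethoxyphenyl)chroman-4-one | COc1cc(OC)c2c(c1)O[C@H](c1cc(OC)c(OC)c(OC)c1)CC2=O | target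

**Total step count:** 6
**Longest linear sequence:** 6 steps (from 1)

**Steps most likely to fail**

Step 5. β-Hydride elimination from a palladium alkoxide, with reductive loss of bromine, or sequestration of palladium by the nearby C1 alkoxide may outrun C–O reductive elimination. The fallback sets out from 7 and moves to a copper manifold, in which alkoxides do not β-eliminate. Aromatic Finkelstein exchange (CuI, trans-N,N'-dimethylcyclohexane-1,2-diamine, NaI, dioxane, 110 °C) should give the aryl iodide (1S,3S)-1-(2-iodo-4,6-dimethoxyphenyl)-3-(3,4,5-trimethoxyphenyl)propane-1,3-diol F1. Ullmann-type intramolecular O-arylation (CuI, 3,4,7,8-tetramethyl-1,10-phenanthroline, Cs2CO3, toluene, 90 °C) should then close the same O1–C8a bond, and the route is rejoined at 8.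

Step 3. The catalyst may fail to tell the two carbonyls apart, or turn over slowly because the substrate rests as a chelating enol, so that conversion or enantiomeric purity at the future C2 falls short. The fallback sets out from 2 and builds the carbinol from an epoxide instead. Claisen–Schmidt condensation with 3,4,5-trimethoxybenzaldehyde (KOH, EtOH, rt) should give the chalcone (E)-1-(2-bromo-4,6-dimethoxyphenyl)-3-(3,4,5-trimethoxyphenyl)prop-2-en-1-one F2. Juliá–Colonna epoxidation (poly-D-leucine, urea–H2O2, DBU, THF), the catalyst antipode expected by analogy with chalcone itself to give the (2S,3R) series, should give (2-bromo-4,6-dimethoxyphenyl)[(2S,3R)-3-(3,4,5-trimethoxyphenyl)oxiran-2-yl]methanone F3. Reductive cleavage of the Cα–O bond (SmI2, THF/MeOH, −78 °C) leaves the benzylic C–O bond intact, and the route is rejoined at 6.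

Step 4. Intramolecular hydride delivery to the di-ortho-substituted aryl ketone may be sluggish, and the acidic medium may ionise the electron-rich benzylic carbinol once it has formed. The fallback sets out from 6 and uses the syn series under non-acidic conditions. Narasaka–Prasad reduction (Et2BOMe, NaBH4, THF/MeOH, −78 °C) should give (1R,3S)-1-(2-bromo-4,6-dimethoxyphenyl)-3-(3,4,5-trimethoxyphenyl)propane-1,3-diol F4. The Pd-catalysed etherification under the conditions of step 5 should give the 2,4-trans alcohol (2S,4R)-5,7-dimethoxy-2-(3,4,5-trimethoxyphenyl)chroman-4-ol F5. Dess–Martin oxidation as in step 6 then rejoins the route at 9.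

**Further compounds**
F1 | step 5 | (1S,3S)-1-(2-iodo-4,6-dimethoxyphenyl)-3-(3,4,5-trimethoxyphenyl)propane-1,3-diol | O[C@H](c1cc(OC)c(OC)c(OC)c1)C[C@H](O)c1c(I)cc(OC)cc1OC
F2 | step 3 | (E)-1-(2-bromo-4,6-dimethoxyphenyl)-3-(3,4,5-trimethoxyphenyl)prop-2-en-1-one | O=C(/C=C/c1cc(OC)c(OC)c(OC)c1)c1c(Br)cc(OC)cc1OC
F3 | step 3 | (2-bromo-4,6-dimethoxyphenyl)[(2S,3R)-3-(3,4,5-trimethoxyphenyl)oxiran-2-yl]methanone | O=C(c1c(Br)cc(OC)cc1OC)[C@H]1O[C@@H]1c1cc(OC)c(OC)c(OC)c1
F4 | step 4 | (1R,3S)-1-(2-bromo-4,6-dimethoxyphenyl)-3-(3,4,5-trimethoxyphenyl)propane-1,3-diol | O[C@H](c1cc(OC)c(OC)c(OC)c1)C[C@@H](O)c1c(Br)cc(OC)cc1OC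
F5 | step 4 | (2S,4R)-5,7-dimethoxy-2-(3,4,5-trimethoxyphenyl)chroman-4-ol | COc1cc(OC)c2c(c1)O[C@H](c1cc(OC)c(OC)c(OC)c1)C[C@H]2O
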